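**Retrosynthetic overview**
1. Target 26 comes from protected biflavone 25 by one BCl3 step (four benzyl ethers and the chelated 5-OMe of unit 2 fall; the 4'-OMe of unit 1 stays).
2. The pyranone of unit 1 (ring C, closed last) comes from deoxybenzoin 21 and 4-methoxybenzoyl chloride by acyl transfer and cyclodehydration.
3. Deoxybenzoin 21 comes from Friedel–Crafts acylation of 1,3,5-tris(benzyloxy)benzene with flavon-6-ylacetic acid 16; 16 comes from a 6-allylflavone set by Claisen rearrangement of a 5-O-allyl ether, which fixes C6 unambiguously.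
4. Key C–C bond: the C2–C3 bond of unit 2, made by intermolecular Claisen–Schmidt aldol condensation of acetophenone 2 with aldehyde 3; the pyranone of unit 2 is closed first.
5. Unit 1 is the 2-(4-methoxyphenyl)chromone; unit 2 is the apigenin-type chromone linked through C6.

Assumption: the SMILES has no stereocentre and no defined axis, so the compound is made as drawn and the hindered 3–6 biaryl axis is not resolved.

**Step 1**
Reactants: 1 2,4,6-trihydroxyacetophenone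
Product: 2 1-[2,4-bis(benzyloxy)-6-hydroxyphenyl]ethanone
Conditions: BnBr (2.1 equiv), K2CO3, DMF, rt, 16 h
Reagents that add atoms: benzyl bromide, BrCc1ccccc1
Why: Williamson ether synthesis in which the para-OH and one ortho-OH react while the remaining ortho-OH stays locked in the hydrogen bond to the ketone.

**Step 2**
Reactants: 2 1-[2,4-bis(benzyloxy)-6-hydroxyphenyl]ethanone; 3 4-(benzyloxy)benzaldehyde
Product: 5 (E)-1-[2,4-bis(benzyloxy)-6-hydroxyphenyl]-3-[4-(benzyloxy)phenyl]prop-2-en-1-one, via aldol adduct 4 (not isolated)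
Conditions: KOH (50% aq.), EtOH/THF, rt, 36 h; then 1 M HCl
Reagents that add atoms: none
Why: Claisen–Schmidt crossed aldol condensation (key fragment-joining C–C bond) of a methyl ketone enolate with a non-enolisable aldehyde, with E1cB dehydration giving the E-enone and no stereocentre.

**Step 3**
Reactants: 5 (E)-1-[2,4-bis(benzyloxy)-6-hydroxyphenyl]-3-[4-(benzyloxy)phenyl]prop-2-en-1-one
Product: 7 5,7-bis(benzyloxy)-2-[4-(benzyloxy)phenyl]chromen-4-one, via flavanone 6 (not isolated)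
Conditions: I2 (10 mol%), DMSO, 130 °C, 3 h
Reagents that add atoms: none
Why: Oxidative cyclisation of a 2'-hydroxychalcone (oxa-Michael closure, then iodine-mediated dehydrogenation with DMSO as terminal oxidant); only one phenol is free, so the ring closes one way.

**Step 4**
Reactants: 7 5,7-bis(benzyloxy)-2-[4-(benzyloxy)phenyl]chromen-4-one
Product: 8 7-(benzyloxy)-2-[4-(benzyloxy)phenyl]-5-hydroxychromen-4-one
Conditions: BCl3 (1.2 equiv), CH2Cl2, −78 °C, 30 min; H2O quench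
Reagents that add atoms: none
Why: Chelation-controlled Lewis-acid ether cleavage; only the benzyl ether peri to the C4 carbonyl is activated at −78 °C.

**Step 5**
Reactants: 8 7-(benzyloxy)-2-[4-(benzyloxy)phenyl]-5-hydroxychromen-4-one; 9 allyl bromide
Product: 10 5-(allyloxy)-7-(benzyloxy)-2-[4-(benzyloxy)phenyl]chromen-4-one
Conditions: K2CO3, DMF, 60 °C, 6 h
Reagents that add atoms: none
Why: Williamson O-allylation of the only free phenol, which needs warm DMF because it is chelated.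

**Step 6**
Reactants: 10 5-(allyloxy)-7-(benzyloxy)-2-[4-(benzyloxy)phenyl]chromen-4-one
Product: 12 6-allyl-7-(benzyloxy)-2-[4-(benzyloxy)phenyl]-5-hydroxychromen-4-one, via ortho-dienone 11 (not isolated)
Conditions: PhNEt2, 200 °C, sealed tube, Ar, 4 h
Reagents that add atoms: none
Why: Aromatic Claisen rearrangement ([3,3]-sigmatropic shift then tautomerisation); C6 is the only ortho position bearing hydrogen, so the carbon handle lands there.

**Step 7**
Reactants: 12 6-allyl-7-(benzyloxy)-2-[4-(benzyloxy)phenyl]-5-hydroxychromen-4-one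
Product: 13 6-allyl-7-(benzyloxy)-2-[4-(benzyloxy)phenyl]-5-methoxychromen-4-one
Conditions: MeI (3 equiv), K2CO3, DMF, 50 °C
Reagents that add atoms: iodomethane, CI
Why: Williamson O-methylation; the small methyl group caps the hindered peri-OH, survives the acidic steps, and is later the only methyl ether removable by chelation.

**Step 8**
Reactants: 13 6-allyl-7-(benzyloxy)-2-[4-(benzyloxy)phenyl]-5-methoxychromen-4-one
Product: 15 2-{7-(benzyloxy)-2-[4-(benzyloxy)phenyl]-5-methoxy-4-oxochromen-6-yl}acetaldehyde, via diol 14 (not isolated)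
Conditions: OsO4 (2 mol%), NaIO4 (4 equiv), 2,6-lutidine, dioxane/H2O 3:1, rt
Reagents that add atoms: OsO4, O=[Os](=O)(=O)=O (catalytic oxygen donor); NaIO4, [Na+].[O-][I](=O)(=O)=O (reoxidant that restocks the oxygen)
Why: Lemieux–Johnson oxidative cleavage; the terminal alkene is dihydroxylated far faster than the electron-poor chromone C2=C3 bond.

**Step 9**
Reactants: 15 2-{7-(benzyloxy)-2-[4-(benzyloxy)phenyl]-5-methoxy-4-oxochromen-6-yl}acetaldehyde
Product: 16 2-{7-(benzyloxy)-2-[4-(benzyloxy)phenyl]-5-methoxy-4-oxochromen-6-yl}acetic acid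
Conditions: NaClO2, NaH2PO4, 2-methylbut-2-ene, t-BuOH/THF/H2O, 0 °C to rt
Reagents that add atoms: NaClO2, [Na+].[O-]Cl=O
Why: Pinnick oxidation of the aldehyde to the acid, with the alkene scavenger trapping hypochlorite so that no ring chlorination occurs.

**Step 10**
Reactants: 17 phloroglucinol
Product: 18 1,3,5-tris(benzyloxy)benzene
Conditions: BnBr (3.5 equiv), K2CO3, DMF, 60 °C, 12 h
Reagents that add atoms: benzyl bromide, BrCc1ccccc1
Why: Threefold Williamson etherification of a cheap triphenol; C-benzylated by-products are removed by crystallisation.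

**Step 11**
Reactants: 16 2-{7-(benzyloxy)-2-[4-(benzyloxy)phenyl]-5-methoxy-4-oxochromen-6-yl}acetic acid; 18 1,3,5-tris(benzyloxy)benzene
Product: 20 2-{7-(benzyloxy)-2-[4-(benzyloxy)phenyl]-5-methoxy-4-oxochromen-6-yl}-1-[2,4,6-tris(benzyloxy)phenyl]ethanone, via mixed anhydride 19 (not isolated)
Conditions: TFAA (1.5 equiv), CH2Cl2, 0 °C, 30 min; then 18 (1.3 equiv), 85% H3PO4 (cat.), 0 °C to rt
Reagents that add atoms: none
Why: Friedel–Crafts acylation through the acyl trifluoroacetate without a strong Lewis acid; the arene is symmetric, so one regioisomer forms and the benzyl ethers survive.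

**Step 12**
Reactants: 20 2-{7-(benzyloxy)-2-[4-(benzyloxy)phenyl]-5-methoxy-4-oxochromen-6-yl}-1-[2,4,6-tris(benzyloxy)phenyl]ethanone
Product: 21 1-[2,4-bis(benzyloxy)-6-hydroxyphenyl]-2-{7-(benzyloxy)-2-[4-(benzyloxy)phenyl]-5-methoxy-4-oxochromen-6-yl}ethanone
Conditions: BCl3 (2.2 equiv), CH2Cl2, −78 °C, 30 min; cold H2O quench
Reagents that add atoms: none
Why: Chelation-controlled mono-debenzylation ortho to the aryl ketone (the two ortho ethers are equivalent and the boron chelate blocks the second); the chelated methyl ether does not cleave at −78 °C.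

**Step 13**
Reactants: 21 1-[2,4-bis(benzyloxy)-6-hydroxyphenyl]-2-{7-(benzyloxy)-2-[4-(benzyloxy)phenyl]-5-methoxy-4-oxochromen-6-yl}ethanone; 22 4-methoxybenzoyl chloride
Product: 23 3,5-bis(benzyloxy)-2-(2-{7-(benzyloxy)-2-[4-(benzyloxy)phenyl]-5-methoxy-4-oxochromen-6-yl}acetyl)phenyl 4-methoxybenzoate
Conditions: Et3N, DMAP (cat.), CH2Cl2, 0 °C to rt
Reagents that add atoms: none
Why: DMAP-catalysed O-acylation of the single free phenol places the aroyl group next to the ketone for the acyl transfer.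

**Step 14**
Reactants: 23 3,5-bis(benzyloxy)-2-(2-{7-(benzyloxy)-2-[4-(benzyloxy)phenyl]-5-methoxy-4-oxochromen-6-yl}acetyl)phenyl 4-methoxybenzoate
Product: 25 5,7-bis(benzyloxy)-3-{7-(benzyloxy)-2-[4-(benzyloxy)phenyl]-5-methoxy-4-oxochromen-6-yl}-2-(4-methoxyphenyl)chromen-4-one, via 1,3-diketone 24 (not isolated)
Conditions: LiN(SiMe3)2 (2.5 equiv), THF, −20 °C to rt; AcOH quench; then TsOH·H2O (cat.), toluene, 90 °C
Reagents that add atoms: none
Why: Baker–Venkataraman rearrangement (the acidic benzylic enolate takes the aroyl group through a six-membered transition state) followed by acid cyclodehydration of the only free phenol onto the 4-methoxybenzoyl carbonyl.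

**Step 15**
Reactants: 25 5,7-bis(benzyloxy)-3-{7-(benzyloxy)-2-[4-(benzyloxy)phenyl]-5-methoxy-4-oxochromen-6-yl}-2-(4-methoxyphenyl)chromen-4-one
Product: 26 5,7-dihydroxy-3-[5,7-dihydroxy-2-(4-hydroxyphenyl)-4-oxochromen-6-yl]-2-(4-methoxyphenyl)chromen-4-one
Conditions: BCl3 (15 equiv), C6HMe5 (15 equiv), CH2Cl2, −78 °C to rt; H2O quench
Reagents that add atoms: none
Why: Lewis-acid debenzylation with a cation scavenger plus chelation-controlled demethylation of the peri-OMe; the unchelated 4'-OMe is inert to BCl3, and no stereocentre exists (the axis is left unresolved).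

**Compound list**
1 | 2,4,6-trihydroxyacetophenone | CC(=O)c1c(O)cc(O)cc1O | starting material
2 | 1-[2,4-bis(benzyloxy)-6-hydroxyphenyl]ethanone | CC(=O)c1c(O)cc(OCc2ccccc2)cc1OCc1ccccc1 | intermediate
3 | 4-(benzyloxy)benzaldehyde | O=Cc1ccc(OCc2ccccc2)cc1 | starting material
4 | 1-[2,4-bis(benzyloxy)-6-hydroxyphenyl]-3-[4-(benzyloxy)phenyl]-3-hydroxypropan-1-one (racemic aldol adduct) | O=C(CC(O)c1ccc(OCc2ccccc2)cc1)c1c(O)cc(OCc2ccccc2)cc1OCc1ccccc1 | intermediate (not isolated)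
5 | (E)-1-[2,4-bis(benzyloxy)-6-hydroxyphenyl]-3-[4-(benzyloxy)phenyl]prop-2-en-1-one | O=C(/C=C/c1ccc(OCc2ccccc2)cc1)c1c(O)cc(OCc2ccccc2)cc1OCc1ccccc1 | intermediate
6 | 5,7-bis(benzyloxy)-2-[4-(benzyloxy)phenyl]chroman-4-one (racemic flavanone) | O=C1CC(c2ccc(OCc3ccccc3)cc2)Oc2cc(OCc3ccccc3)cc(OCc3ccccc3)c12 | intermediate (not isolated)
7 | 5,7-bis(benzyloxy)-2-[4-(benzyloxy)phenyl]chromen-4-one | O=c1cc(-c2ccc(OCc3ccccc3)cc2)oc2cc(OCc3ccccc3)cc(OCc3ccccc3)c12 | intermediate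
8 | 7-(benzyloxy)-2-[4-(benzyloxy)phenyl]-5-hydroxychromen-4-one | O=c1cc(-c2ccc(OCc3ccccc3)cc2)oc2cc(OCc3ccccc3)cc(O)c12 | intermediate
9 | allyl bromide (3-bromoprop-1-ene) | C=CCBr | starting material
10 | 5-(allyloxy)-7-(benzyloxy)-2-[4-(benzyloxy)phenyl]chromen-4-one | C=CCOc1cc(OCc2ccccc2)cc2oc(-c3ccc(OCc4ccccc4)cc3)cc(=O)c12 | intermediate
11 | 6-allyl-7-(benzyloxy)-2-[4-(benzyloxy)phenyl]-6H-chromene-4,5-dione (racemic ortho-dienone) | C=CCC1C(OCc2ccccc2)=CC2=C(C1=O)C(=O)C=C(c1ccc(OCc3ccccc3)cc1)O2 | intermediate (not isolated)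
12 | 6-allyl-7-(benzyloxy)-2-[4-(benzyloxy)phenyl]-5-hydroxychromen-4-one | C=CCc1c(OCc2ccccc2)cc2oc(-c3ccc(OCc4ccccc4)cc3)cc(=O)c2c1O | intermediate
13 | 6-allyl-7-(benzyloxy)-2-[4-(benzyloxy)phenyl]-5-methoxychromen-4-one | C=CCc1c(OCc2ccccc2)cc2oc(-c3ccc(OCc4ccccc4)cc3)cc(=O)c2c1OC | intermediate
14 | 7-(benzyloxy)-2-[4-(benzyloxy)phenyl]-6-(2,3-dihydroxypropyl)-5-methoxychromen-4-one (racemic diol) | OCC(O)Cc1c(OCc2ccccc2)cc2oc(-c3ccc(OCc4ccccc4)cc3)cc(=O)c2c1OC | intermediate (not isolated)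
15 | 2-{7-(benzyloxy)-2-[4-(benzyloxy)phenyl]-5-methoxy-4-oxochromen-6-yl}acetaldehyde | O=CCc1c(OCc2ccccc2)cc2oc(-c3ccc(OCc4ccccc4)cc3)cc(=O)c2c1OC | intermediate
16 | 2-{7-(benzyloxy)-2-[4-(benzyloxy)phenyl]-5-methoxy-4-oxochromen-6-yl}acetic acid | OC(=O)Cc1c(OCc2ccccc2)cc2oc(-c3ccc(OCc4ccccc4)cc3)cc(=O)c2c1OC | intermediate
17 | phloroglucinol (benzene-1,3,5-triol) | Oc1cc(O)cc(O)c1 | starting material
18 | 1,3,5-tris(benzyloxy)benzene | c1ccc(COc2cc(OCc3ccccc3)cc(OCc3ccccc3)c2)cc1 | intermediate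
19 | mixed anhydride of acid 16 and trifluoroacetic acid | O=C(Cc1c(OCc2ccccc2)cc2oc(-c3ccc(OCc4ccccc4)cc3)cc(=O)c2c1OC)OC(=O)C(F)(F)F | intermediate (not isolated)
20 | 2-{7-(benzyloxy)-2-[4-(benzyloxy)phenyl]-5-methoxy-4-oxochromen-6-yl}-1-[2,4,6-tris(benzyloxy)phenyl]ethanone | O=C(Cc1c(OCc2ccccc2)cc2oc(-c3ccc(OCc4ccccc4)cc3)cc(=O)c2c1OC)c1c(OCc2ccccc2)cc(OCc2ccccc2)cc1OCc1ccccc1 | intermediate
21 | 1-[2,4-bis(benzyloxy)-6-hydroxyphenyl]-2-{7-(benzyloxy)-2-[4-(benzyloxy)phenyl]-5-methoxy-4-oxochromen-6-yl}ethanone | O=C(Cc1c(OCc2ccccc2)cc2oc(-c3ccc(OCc4ccccc4)cc3)cc(=O)c2c1OC)c1c(O)cc(OCc2ccccc2)cc1OCc1ccccc1 | intermediate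
22 | 4-methoxybenzoyl chloride | COc1ccc(cc1)C(Cl)=O | starting material
23 | 3,5-bis(benzyloxy)-2-(2-{7-(benzyloxy)-2-[4-(benzyloxy)phenyl]-5-methoxy-4-oxochromen-6-yl}acetyl)phenyl 4-methoxybenzoate | COc1ccc(cc1)C(=O)Oc1cc(OCc2ccccc2)cc(OCc2ccccc2)c1C(=O)Cc1c(OCc2ccccc2)cc2oc(-c3ccc(OCc4ccccc4)cc3)cc(=O)c2c1OC | intermediate
24 | 1-[2,4-bis(benzyloxy)-6-hydroxyphenyl]-2-{7-(benzyloxy)-2-[4-(benzyloxy)phenyl]-5-methoxy-4-oxochromen-6-yl}-3-(4-methoxyphenyl)propane-1,3-dione (racemic at C2, enolisable) | COc1ccc(cc1)C(=O)C(C(=O)c1c(O)cc(OCc2ccccc2)cc1OCc1ccccc1)c1c(OCc2ccccc2)cc2oc(-c3ccc(OCc4ccccc4)cc3)cc(=O)c2c1OC | intermediate (not isolated)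
25 | 5,7-bis(benzyloxy)-3-{7-(benzyloxy)-2-[4-(benzyloxy)phenyl]-5-methoxy-4-oxochromen-6-yl}-2-(4-methoxyphenyl)chromen-4-one | COc1ccc(cc1)-c1oc2cc(OCc3ccccc3)cc(OCc3ccccc3)c2c(=O)c1-c1c(OCc2ccccc2)cc2oc(-c3ccc(OCc4ccccc4)cc3)cc(=O)c2c1OC | intermediate
26 | 5,7-dihydroxy-3-[5,7-dihydroxy-2-(4-hydroxyphenyl)-4-oxochromen-6-yl]-2-(4-methoxyphenyl)chromen-4-one (no stereocentre) | COc1ccc(-c2oc3cc(O)cc(O)c3c(=O)c2-c2c(O)cc3oc(-c4ccc(O)cc4)cc(=O)c3c2O)cc1 | target

**Step count and risks**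
Total steps: 15. Longest linear sequence: 14 steps (steps 1–9 and 11–15 from compound 1); step 10 is a one-step side branch.

Three steps most likely to fail:

Step 6 (Claisen rearrangement on a flavone at 200 °C; possible decomposition or some para-migration). The fallback sets out from 8 and comes back at 13, replacing steps 5–7 by electrophilic substitution and cross-coupling. Compound 8 is iodinated ortho to the free 5-OH with BnMe3N·ICl2 and CaCO3 (CH2Cl2/MeOH, rt) to give 7-(benzyloxy)-2-[4-(benzyloxy)phenyl]-5-hydroxy-6-iodochromen-4-one F1. O-Methylation (MeI, K2CO3, DMF, 50 °C) gives 7-(benzyloxy)-2-[4-(benzyloxy)phenyl]-6-iodo-5-methoxychromen-4-one F2. Stille allylation with allyltributylstannane (Pd(PPh3)4, LiCl, DMF, 90 °C) then delivers 13.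

Step 11 (Friedel–Crafts acylation of an acid-sensitive tribenzyl ether by a bulky acid). The fallback sets out from 15 and comes back at 21, bypassing steps 9–12 by a Houben–Hoesch route. Aldehyde 15 is converted with I2 and aqueous NH3 in THF into 2-{7-(benzyloxy)-2-[4-(benzyloxy)phenyl]-5-methoxy-4-oxochromen-6-yl}acetonitrile F3. Reaction with phloroglucinol 17 (ZnCl2, dry HCl, Et2O/dioxane, 0 °C) gives the ketiminium chloride of the trihydroxyphenyl ketone F4. Hydrolysis in water at 90 °C gives 2-{7-(benzyloxy)-2-[4-(benzyloxy)phenyl]-5-methoxy-4-oxochromen-6-yl}-1-(2,4,6-trihydroxyphenyl)ethanone F5. Benzylation with BnBr (2.1 equiv) and K2CO3 in DMF leaves the chelated ortho-OH free and gives 21.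

Step 14 (acyl transfer and ring closure at a carbon flanked by two ortho-disubstituted aryl groups; possible retro-Claisen loss of the aroyl group). The fallback sets out from 21 and comes back at 25, bypassing steps 13 and 14 by an aldol route. Compound 21 is condensed with commercial 4-methoxybenzaldehyde (piperidine, EtOH, reflux; aldol condensation then oxa-Michael closure) to give 5,7-bis(benzyloxy)-3-{7-(benzyloxy)-2-[4-(benzyloxy)phenyl]-5-methoxy-4-oxochromen-6-yl}-2-(4-methoxyphenyl)chroman-4-one F6 (racemic, trans favoured). Dehydrogenation with DDQ in dioxane at 100 °C removes both stereocentres and gives 25.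

**Further compounds**
F1 | step 6 | 7-(benzyloxy)-2-[4-(benzyloxy)phenyl]-5-hydroxy-6-iodochromen-4-one | O=c1cc(-c2ccc(OCc3ccccc3)cc2)oc2cc(OCc3ccccc3)c(I)c(O)c12
F2 | step 6 | 7-(benzyloxy)-2-[4-(benzyloxy)phenyl]-6-iodo-5-methoxychromen-4-one | COc1c(I)c(OCc2ccccc2)cc2oc(-c3ccc(OCc4ccccc4)cc3)cc(=O)c12
F3 | step 11 | 2-{7-(benzyloxy)-2-[4-(benzyloxy)phenyl]-5-methoxy-4-oxochromen-6-yl}acetonitrile | N#CCc1c(OCc2ccccc2)cc2oc(-c3ccc(OCc4ccccc4)cc3)cc(=O)c2c1OC
F4 | step 11 | 2-{7-(benzyloxy)-2-[4-(benzyloxy)phenyl]-5-methoxy-4-oxochromen-6-yl}-1-(2,4,6-trihydroxyphenyl)ethaniminium chloride | [NH2+]=C(Cc1c(OCc2ccccc2)cc2oc(-c3ccc(OCc4ccccc4)cc3)cc(=O)c2c1OC)c1c(O)cc(O)cc1O.[Cl-]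
F5 | step 11 | 2-{7-(benzyloxy)-2-[4-(benzyloxy)phenyl]-5-methoxy-4-oxochromen-6-yl}-1-(2,4,6-trihydroxyphenyl)ethanone | O=C(Cc1c(OCc2ccccc2)cc2oc(-c3ccc(OCc4ccccc4)cc3)cc(=O)c2c1OC)c1c(O)cc(O)cc1O
F6 | step 14 | 5,7-bis(benzyloxy)-3-{7-(benzyloxy)-2-[4-(benzyloxy)phenyl]-5-methoxy-4-oxochromen-6-yl}-2-(4-methoxyphenyl)chroman-4-one (racemic, trans favoured) | COc1ccc(cc1)C1Oc2cc(OCc3ccccc3)cc(OCc3ccccc3)c2C(=O)C1c1c(OCc2ccccc2)cc2oc(-c3ccc(OCc4ccccc4)cc3)cc(=O)c2c1OC
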